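**Plan**

- Cuts: the five phenols are masked as methyl ethers. The ring B C–Br bond and the ring A C3–Br bond are cut as electrophilic brominations, and the ring A C2–Br bond is traced through a diazonium salt and an amine back to a nitro group. Ring A is then cut at C1–C2 and C2–C3, which removes C2 as nitromethane and leaves a 4H-pyran-4-one. Last, the CH2–ring B bond is cut to a chloromethylpyranone from kojic acid and 1,3,5-trimethoxybenzene.
- Feature: ring A has CH2 on C1, H on C6 and oxygen on C5 and C4. This is the run C2 (CH2OH), C3 (H), C4 (C=O), C5 (OH) of kojic acid, and ring A C3 is kojic C6. Only C2 is missing, and it sits where the pyranone ring oxygen is.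
- Forward order: ring B is bought whole and joined to the kojic acid frame by a Negishi coupling. Ring A then arises when nitromethane replaces the ring oxygen of the pyranone. O-methylation, nitro reduction, double bromination, Sandmeyer bromination and global demethylation follow.
- Stereochemistry: vidalol A has no stereocentre and no stereogenic double bond. Only regiochemistry matters, and it is fixed by the pyranone substitution pattern, by the amine as ortho director and by the symmetry of ring B.

Key step: step 4

Remark: ring A is the dibromocatechol ring, numbered C1 (CH2), C2 (Br), C3 (Br), C4 (OH), C5 (OH), C6 (H); ring B is the bromophloroglucinol ring; pyranone atoms keep the kojic acid numbering (O1, C2 to C6).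

**Route**

Step 1
Reactants: 1 kojic acid (5-hydroxy-2-(hydroxymethyl)-4H-pyran-4-one)
Product: 2 2-(hydroxymethyl)-5-methoxy-4H-pyran-4-one
Conditions: Me2SO4 (1.1 equiv), KOH (1.1 equiv), H2O, 0 °C → rt
Reagents that add atoms: dimethyl sulfate, COS(=O)(=O)OC
Why: Only the acidic enolic 5-OH is ionised by one equivalent of aqueous KOH, so the Williamson O-methylation should take place there and leave the primary alcohol free.

Step 2
Reactants: 2 2-(hydroxymethyl)-5-methoxy-4H-pyran-4-one
Product: 3 2-(chloromethyl)-5-methoxy-4H-pyran-4-one
Conditions: SOCl2 (1.5 equiv), CH2Cl2, 0 °C → rt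
Reagents that add atoms: thionyl chloride, O=S(Cl)Cl
Why: Deoxychlorination through the chlorosulfite should turn the primary, allylic-type alcohol into the chloride, while the vinylogous ester of the pyranone is inert to SOCl2 at room temperature.

Step 3
Reactants: 4 1,3,5-trimethoxybenzene; 3 2-(chloromethyl)-5-methoxy-4H-pyran-4-one
Product: 7 5-methoxy-2-(2,4,6-trimethoxybenzyl)-4H-pyran-4-one, via (2,4,6-trimethoxyphenyl)lithium 5 (not isolated), via (2,4,6-trimethoxyphenyl)zinc chloride 6 (not isolated)
Conditions: 4, n-BuLi (1.05 equiv), THF, 0 °C → rt; ZnCl2 (1.1 equiv), 0 °C; then 3, Pd(PPh3)4 (5 mol %), THF, 50 °C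
Reagents that add atoms: none
Why: Ortho-lithiation of 4 between two methoxy groups and transmetalation to zinc give a non-basic arylzinc that tolerates the pyranone carbonyl, and zerovalent palladium inserts readily into the activated primary C–Cl bond of 3, so a Negishi cross-coupling should form the CH2–aryl bond with no β-hydride pathway available.

Step 4
Reactants: 7 5-methoxy-2-(2,4,6-trimethoxybenzyl)-4H-pyran-4-one; 8 nitromethane
Product: 10 2-methoxy-4-nitro-5-(2,4,6-trimethoxybenzyl)phenol, via open-chain nitro diketone 9 (not isolated)
Conditions: 8 (5 equiv), t-BuOK (3 equiv), t-BuOH–THF, rt → 70 °C; then 1 M HCl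
Reagents that add atoms: none
Why: The nitronate of 8 adds in conjugate fashion to an α carbon of the pyranone (drawn at the unsubstituted C6), the adduct opens by β-elimination of the ring oxygen as a diketone enolate to give 9, and the nitro-stabilised carbanion then attacks the ketone carbon that was pyranone C2, after which loss of water and enolisation of the former C4 carbonyl give the nitrophenoxide. The closest known reaction type is the base-mediated exchange of the ring oxygen of 4H-pyran-4-ones and pyrylium salts for the carbon of nitromethane, which gives 4-nitrophenols and nitrobenzenes. Ring A closes by a 6-exo-trig intramolecular nitro-aldol (Henry) addition followed by dehydration, which forms C1–C2 after the conjugate addition has formed C2–C3 (ring A numbering). No stereocentre is created, and the alkene geometry of 9 needed for closure can be reached through the delocalised nitronate before aromatisation removes it. The step needs carbon addition to the ring to prevail over deprotonation of the CH2 bridge and over addition to the carbonyl carbon; both of these are reversible whereas aromatisation is not, and attack at C2 instead of C6 leads through an isomeric open chain to the same arene, so no regiochemical question arises.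

Step 5
Reactants: 10 2-methoxy-4-nitro-5-(2,4,6-trimethoxybenzyl)phenol
Product: 11 2-(4,5-dimethoxy-2-nitrobenzyl)-1,3,5-trimethoxybenzene
Conditions: MeI (1.5 equiv), K2CO3 (2 equiv), DMF, rt
Reagents that add atoms: iodomethane, CI
Why: The 4-nitrophenoxide formed with K2CO3 should be alkylated on oxygen by iodomethane (Williamson ether synthesis), which removes the only free phenol so that the later bromination of ring A is steered by the amine alone.

Step 6
Reactants: 11 2-(4,5-dimethoxy-2-nitrobenzyl)-1,3,5-trimethoxybenzene
Product: 12 4,5-dimethoxy-2-(2,4,6-trimethoxybenzyl)aniline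
Conditions: H2 (1 atm), 10% Pd/C, EtOAc–EtOH, rt
Reagents that add atoms: none
Why: Catalytic hydrogenation over palladium should reduce the aryl nitro group cleanly to the aniline, because no halogen or other reducible group is present at this stage.

Step 7
Reactants: 12 4,5-dimethoxy-2-(2,4,6-trimethoxybenzyl)aniline
Product: 13 2-bromo-6-(3-bromo-2,4,6-trimethoxybenzyl)-3,4-dimethoxyaniline
Conditions: NBS (2.0 equiv), MeCN, −20 → 0 °C
Reagents that add atoms: N-bromosuccinimide, O=C1CCC(=O)N1Br
Why: Electrophilic aromatic bromination should go first to the two most nucleophilic carbons, namely C3 of ring A (the only free position ortho to NH2, also ortho to a methoxy group) and one of the two equivalent free carbons of ring B, and the bromine that enters ring B slows a second attack there, so two equivalents of NBS are expected to stop at the dibromide.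

Step 8
Reactants: 13 2-bromo-6-(3-bromo-2,4,6-trimethoxybenzyl)-3,4-dimethoxyaniline
Product: 15 2-bromo-4-(2,3-dibromo-4,5-dimethoxybenzyl)-1,3,5-trimethoxybenzene, via arenediazonium bromide 14 (not isolated)
Conditions: t-BuONO (1.5 equiv), CuBr2 (1.2 equiv), MeCN, 0 → 60 °C
Reagents that add atoms: copper dibromide, Br[Cu]Br
Why: In this Sandmeyer bromination with in situ diazotisation, t-BuONO converts the amine into diazonium ion 14, copper-mediated electron transfer releases N2, and the aryl radical should take bromine from CuBr2 faster than it can attack ring B, whose two ortho carbons carry methoxy groups and so offer no Pschorr-type closure.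

Step 9
Reactants: 15 2-bromo-4-(2,3-dibromo-4,5-dimethoxybenzyl)-1,3,5-trimethoxybenzene
Product: 16 vidalol A (2-bromo-4-(2,3-dibromo-4,5-dihydroxybenzyl)benzene-1,3,5-triol)
Conditions: BBr3 (8 equiv), CH2Cl2, −78 °C → rt; then ice-water
Reagents that add atoms: none
Why: BBr3 coordinates each methoxy oxygen and bromide then cleaves the O–CH3 bond (Lewis acid ether cleavage), which should free all five phenols while the aryl bromides and the diarylmethane bridge stay intact.

**Compound list**

1 | kojic acid, 5-hydroxy-2-(hydroxymethyl)-4H-pyran-4-one | OCc1cc(=O)c(O)co1 | starting material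
2 | 2-(hydroxymethyl)-5-methoxy-4H-pyran-4-one | COc1coc(CO)cc1=O | intermediate
3 | 2-(chloromethyl)-5-methoxy-4H-pyran-4-one | COc1coc(CCl)cc1=O | intermediate
4 | 1,3,5-trimethoxybenzene | COc1cc(OC)cc(OC)c1 | starting material
5 | (2,4,6-trimethoxyphenyl)lithium | [Li]c1c(OC)cc(OC)cc1OC | intermediate
6 | (2,4,6-trimethoxyphenyl)zinc chloride | Cl[Zn]c1c(OC)cc(OC)cc1OC | intermediate
7 | 5-methoxy-2-(2,4,6-trimethoxybenzyl)-4H-pyran-4-one | COc1coc(Cc2c(OC)cc(OC)cc2OC)cc1=O | intermediate
8 | nitromethane | C[N+](=O)[O-] | starting material
9 | (5E)-5-methoxy-7-nitro-1-(2,4,6-trimethoxyphenyl)hept-5-ene-2,4-dione (present as its enolate and nitronate salts) | [O-][N+](=O)C/C=C(OC)\C(=O)CC(=O)Cc1c(OC)cc(OC)cc1OC | intermediate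
10 | 2-methoxy-4-nitro-5-(2,4,6-trimethoxybenzyl)phenol | COc1cc([N+](=O)[O-])c(Cc2c(OC)cc(OC)cc2OC)cc1O | intermediate
11 | 2-(4,5-dimethoxy-2-nitrobenzyl)-1,3,5-trimethoxybenzene | COc1cc([N+](=O)[O-])c(Cc2c(OC)cc(OC)cc2OC)cc1OC | intermediate
12 | 4,5-dimethoxy-2-(2,4,6-trimethoxybenzyl)aniline | COc1cc(N)c(Cc2c(OC)cc(OC)cc2OC)cc1OC | intermediate
13 | 2-bromo-6-(3-bromo-2,4,6-trimethoxybenzyl)-3,4-dimethoxyaniline | COc1cc(Cc2c(OC)cc(OC)c(Br)c2OC)c(N)c(Br)c1OC | intermediate
14 | 2-bromo-6-(3-bromo-2,4,6-trimethoxybenzyl)-3,4-dimethoxybenzenediazonium bromide | COc1cc(Cc2c(OC)cc(OC)c(Br)c2OC)c([N+]#N)c(Br)c1OC.[Br-] | intermediate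
15 | 2-bromo-4-(2,3-dibromo-4,5-dimethoxybenzyl)-1,3,5-trimethoxybenzene | COc1cc(Cc2c(OC)cc(OC)c(Br)c2OC)c(Br)c(Br)c1OC | intermediate
16 | vidalol A, 2-bromo-4-(2,3-dibromo-4,5-dihydroxybenzyl)benzene-1,3,5-triol | Oc1cc(Cc2c(O)cc(O)c(Br)c2O)c(Br)c(Br)c1O | target

**Step count and risks**

Total steps: 9. Longest linear sequence: 9 steps, from kojic acid 1 to vidalol A 16; 1,3,5-trimethoxybenzene 4 and nitromethane 8 enter as purchased partners.

Steps most likely to fail:

1. Step 4. The base may open the pyranone without productive reclosure and degrade it to open-chain enolates. Nitromethane may also self-condense under the strong base, or deprotonation of the CH2 bridge may leave the nitronate without an electrophile. The fallback sets out from 4: arylzinc chloride 6 is prepared as in step 3 and cross-coupled (Pd(PPh3)4, THF, 50 °C) with purchased 4,5-dimethoxy-2-nitrobenzyl bromide F1. This Negishi coupling should give 11 directly, so the route is rejoined at 11. Ring A is then bought and no longer built from the pyranone.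

2. Step 3. Transmetalation of the doubly ortho-substituted arylzinc may be slow, so that reductive homocoupling of the chloride or protonation of the arylzinc takes over. The fallback sets out from 2 and joins the fragments at the aldehyde oxidation level. MnO2 in CH2Cl2 should oxidise the allylic-type alcohol of 2 to 5-methoxy-4-oxo-4H-pyran-2-carbaldehyde F2. Aryllithium 5, made from 4 as in step 3, is added at −78 °C to the aldehyde, the most electrophilic carbonyl, to give racemic 2-[hydroxy(2,4,6-trimethoxyphenyl)methyl]-5-methoxy-4H-pyran-4-one F3. Ionic deoxygenation with Et3SiH and CF3CO2H in CH2Cl2, through the cation stabilised by the trimethoxyphenyl ring, should then give 7, where the route is rejoined.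

3. Step 7. Site selectivity between the two electron-rich rings may be lost, ring B may take a second bromine, or the aminodimethoxyarene may be oxidised by NBS. The fallback sets out from 11 and introduces the two bromines one at a time. One equivalent of NBS in MeCN at 0 °C should brominate only ring B, because the nitro group deactivates ring A, and give 2-bromo-4-(4,5-dimethoxy-2-nitrobenzyl)-1,3,5-trimethoxybenzene F4. Reduction with Fe and NH4Cl in EtOH–H2O at 70 °C, which spares the aryl bromide, should give 2-(3-bromo-2,4,6-trimethoxybenzyl)-4,5-dimethoxyaniline F5. One equivalent of NBS at −20 °C then brominates ortho to the amine and gives 13, where the route is rejoined.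

**Further compounds**

F1 | step 4 | 4,5-dimethoxy-2-nitrobenzyl bromide (purchased) | COc1cc(CBr)c([N+](=O)[O-])cc1OC
F2 | step 3 | 5-methoxy-4-oxo-4H-pyran-2-carbaldehyde | COc1coc(C=O)cc1=O
F3 | step 3 | 2-[hydroxy(2,4,6-trimethoxyphenyl)methyl]-5-methoxy-4H-pyran-4-one (racemic) | COc1coc(C(O)c2c(OC)cc(OC)cc2OC)cc1=O
F4 | step 7 | 2-bromo-4-(4,5-dimethoxy-2-nitrobenzyl)-1,3,5-trimethoxybenzene | COc1cc([N+](=O)[O-])c(Cc2c(OC)cc(OC)c(Br)c2OC)cc1OC
F5 | step 7 | 2-(3-bromo-2,4,6-trimethoxybenzyl)-4,5-dimethoxyaniline | COc1cc(N)c(Cc2c(OC)cc(OC)c(Br)c2OC)cc1OC
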